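**Retrosynthetic overview**

The strategy rests on the 1,2-dioxolane ring (O1–O2–C3–C4–C5; side chain C1′–C15′ on C5): its two peroxide-bearing carbons C3 and C5 are both quaternary and flank the single ring CH2 (C4), so each can be reached through a tertiary cation and neither carries a hydrogen that base could remove.
1. Last: the C3–CH2CO2H arm comes from a C3–CH2CH2OSi arm (desilylation, two-stage oxidation).
2. Side chain: C9′=C10′ by Julia olefination of a C7′–C9′ (E)-enal with the benzothiazolyl sulfone of (Z)-hex-3-en-1-ol (C10′–C15′, Z alkene already in place); C7′=C8′ by Wittig formyl-olefination of the C7′ aldehyde.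
3. Ring (the only one, made in a single step): C4–C5 and O2–C3 by (3+2) annulation of the peroxycarbenium ion of a methyl-ketone silyl peroxyketal (C5, O1, O2) with a 1,1-disubstituted alkene (C4, C3); trans racemate separated, then resolved on a chiral phase.
4. Partners: the peroxyketal from 6-bromohexan-1-ol and methallyl Grignard reagent by acetylation, ozonolysis in methanol and silylation; the alkene from 3-methylbut-3-en-1-ol.

Key step: step 6

Remark (assumption): the annulation is not enantioselective. Its product and all later compounds are named and drawn as the one enantiomer that is carried on after the chromatographic separations described in step 6 (silica, then chiral stationary phase), which are counted with that step.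

**Route**

Step 1
Reactants: 1 6-bromohexan-1-ol; 2 (2-methylprop-2-en-1-yl)magnesium chloride
Product: 3 8-methylnon-8-en-1-ol
Conditions: 2 (2.3 equiv), Li2CuCl4 (3 mol %), THF, −20 °C → rt; H2O
Reagents that add atoms: none
Why: Copper-catalysed sp3–sp3 cross-coupling (Kochi type) of the primary bromide with the allylic Grignard reagent, whose first equivalent only deprotonates the alcohol and whose symmetrical allyl termini leave no regiochemical ambiguity.

Step 2
Reactants: 3 8-methylnon-8-en-1-ol
Product: 4 8-methylnon-8-en-1-yl acetate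
Conditions: Ac2O, pyridine, DMAP (cat.), CH2Cl2, 0 °C → rt
Reagents that add atoms: acetic anhydride, CC(=O)OC(C)=O
Why: DMAP-catalysed acylation of the primary alcohol, which turns the chain end into a saturated, non-nucleophilic group for the ozonolysis and the cationic key step.

Step 3
Reactants: 4 8-methylnon-8-en-1-yl acetate
Product: 5 8-hydroperoxy-8-methoxynonyl acetate (racemic)
Conditions: O3, CH2Cl2/MeOH, −78 °C; N2 purge; concentration below 30 °C
Reagents that add atoms: ozone, [O-][O+]=O; methanol, CO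
Why: Criegee ozonolysis with solvent capture: the primary ozonide of the 1,1-disubstituted alkene should fragment mainly to formaldehyde and the ketone-derived carbonyl oxide, which methanol traps as the α-methoxy hydroperoxide without reductive work-up.

Step 4
Reactants: 5 8-hydroperoxy-8-methoxynonyl acetate
Product: 6 8-methoxy-8-[(triethylsilyl)peroxy]nonyl acetate (racemic)
Conditions: Et3SiCl, imidazole, DMF, 0 °C
Reagents that add atoms: chlorotriethylsilane, CC[Si](Cl)(CC)CC
Why: O-silylation of the hydroperoxide; the ketal carbon bears no hydrogen, so the base cannot trigger a Kornblum–DeLaMare fragmentation.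

Step 5
Reactants: 7 3-methylbut-3-en-1-ol
Product: 8 tert-butyl[(3-methylbut-3-en-1-yl)oxy]diphenylsilane
Conditions: t-BuPh2SiCl, imidazole, CH2Cl2, rt
Reagents that add atoms: tert-butyl(chloro)diphenylsilane, CC(C)(C)[Si](Cl)(c1ccccc1)c1ccccc1
Why: Silylation of the primary alcohol; the bulky silyl ether is stable to SnCl4 at low temperature and cannot act as a neighbouring group.

Step 6
Reactants: 6 8-methoxy-8-[(triethylsilyl)peroxy]nonyl acetate; 8 tert-butyl[(3-methylbut-3-en-1-yl)oxy]diphenylsilane
Product: 9 7-[(3S,5S)-5-(2-{[tert-butyl(diphenyl)silyl]oxy}ethyl)-3,5-dimethyl-1,2-dioxolan-3-yl]heptyl acetate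
Conditions: 8 (3 equiv), SnCl4 (1.5 equiv), CH2Cl2, −78 °C; H2O; SiO2 chromatography (trans from cis racemate); preparative HPLC on a cellulose tris(3,5-dimethylphenylcarbamate) phase
Reagents that add atoms: none
Why: SnCl4 abstracts methoxide from 6 to give a peroxycarbenium ion at C5; the unsubstituted CH2 terminus of 8 adds to it in the Markovnikov sense (C4–C5), and the tertiary carbocation so formed at C3 is captured by the neighbouring silylperoxy oxygen (O2–C3) with loss of the triethylsilyl group. The closest known reaction type is the Lewis-acid-promoted (3+2) annulation of silyl peroxyketals with alkenes, for which a dialkyl ketone peroxyketal and a 1,1-disubstituted alkene are the best-suited partner classes. The 1,2-dioxolane closes stepwise and cationically: after the intermolecular C–C bond formation the ring is shut by intramolecular O-attack on the tertiary cation through a five-membered, envelope-like transition state. Both stereocentres (C3 and C5) are created here from achiral partners and planar cations, so there is no absolute control, and the relative configuration rests only on the small steric difference between methyl and CH2R on each carbon, from which at most a modest bias for the two long arms trans is expected; the trans racemate is therefore separated from the cis one on silica and (3S,5S)-9 is taken from it on the chiral phase. The step needs chemoselectivity for a single π-nucleophile and for ring closure over proton loss: the chain end of 6 is a saturated acetate, the silyl ether of 8 cannot participate, and low temperature with excess 8 should favour capture of the short-lived cation by oxygen.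

Step 7
Reactants: 9 7-[(3S,5S)-5-(2-{[tert-butyl(diphenyl)silyl]oxy}ethyl)-3,5-dimethyl-1,2-dioxolan-3-yl]heptyl acetate
Product: 10 7-[(3S,5S)-5-(2-{[tert-butyl(diphenyl)silyl]oxy}ethyl)-3,5-dimethyl-1,2-dioxolan-3-yl]heptan-1-ol
Conditions: K2CO3 (0.2 equiv), MeOH, rt
Reagents that add atoms: none
Why: Base-catalysed transesterification of the primary acetate; the dioxolane has no hydrogen on either peroxide carbon and therefore tolerates methoxide, and the silyl ether is untouched.

Step 8
Reactants: 10 7-[(3S,5S)-5-(2-{[tert-butyl(diphenyl)silyl]oxy}ethyl)-3,5-dimethyl-1,2-dioxolan-3-yl]heptan-1-ol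
Product: 11 7-[(3S,5S)-5-(2-{[tert-butyl(diphenyl)silyl]oxy}ethyl)-3,5-dimethyl-1,2-dioxolan-3-yl]heptanal
Conditions: Dess–Martin periodinane, CH2Cl2, 0 °C → rt
Reagents that add atoms: none
Why: Dess–Martin oxidation of the primary alcohol to the C7′ aldehyde with a hypervalent iodine oxidant that leaves the dialkyl peroxide alone.

Step 9
Reactants: 11 7-[(3S,5S)-5-(2-{[tert-butyl(diphenyl)silyl]oxy}ethyl)-3,5-dimethyl-1,2-dioxolan-3-yl]heptanal; 12 (triphenylphosphoranylidene)acetaldehyde
Product: 13 (2E)-9-[(3S,5S)-5-(2-{[tert-butyl(diphenyl)silyl]oxy}ethyl)-3,5-dimethyl-1,2-dioxolan-3-yl]non-2-enal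
Conditions: 12 (1.2 equiv), toluene, 80 °C
Reagents that add atoms: none
Why: Wittig reaction with a stabilised formylmethylene ylide, which should set C7′=C8′ as the E isomer and brings no reagent that reduces the O–O bond.

Step 10
Reactants: 14 (3Z)-hex-3-en-1-ol
Product: 15 2-{[(3Z)-hex-3-en-1-yl]sulfanyl}-1,3-benzothiazole
Conditions: 1,3-benzothiazole-2-thiol, PPh3, DIAD, THF, 0 °C → rt
Reagents that add atoms: 1,3-benzothiazole-2-thiol, Sc1nc2ccccc2s1
Why: Mitsunobu thioetherification (SN2 at the primary carbon by the acidic heteroaryl thiol), which leaves the Z alkene untouched.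

Step 11
Reactants: 15 2-{[(3Z)-hex-3-en-1-yl]sulfanyl}-1,3-benzothiazole
Product: 16 2-{[(3Z)-hex-3-en-1-yl]sulfonyl}-1,3-benzothiazole
Conditions: (NH4)6Mo7O24·4H2O (cat.), 30% aq. H2O2, EtOH, 0 °C → rt
Reagents that add atoms: hydrogen peroxide, OO
Why: Molybdate-catalysed oxidation of the sulfide to the sulfone, in which the peroxomolybdate attacks sulfur much faster than an isolated disubstituted alkene.

Step 12
Reactants: 13 (2E)-9-[(3S,5S)-5-(2-{[tert-butyl(diphenyl)silyl]oxy}ethyl)-3,5-dimethyl-1,2-dioxolan-3-yl]non-2-enal; 16 2-{[(3Z)-hex-3-en-1-yl]sulfonyl}-1,3-benzothiazole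
Product: 17 tert-butyl(2-{(3S,5S)-3,5-dimethyl-5-[(7E,9E,12Z)-pentadeca-7,9,12-trien-1-yl]-1,2-dioxolan-3-yl}ethoxy)diphenylsilane
Conditions: NaN(SiMe3)2 (1.3 equiv) added to 13 and 16 (1.3 equiv), THF, −78 °C → rt
Reagents that add atoms: none
Why: One-pot Julia olefination of an alkyl benzothiazolyl sulfone with a conjugated aldehyde (addition, Smiles rearrangement, loss of SO2 and benzothiazolone), a combination in which the allylically stabilised elimination intermediate can equilibrate and should deliver C9′=C10′ as the E isomer, while the fully substituted peroxide tolerates the amide base.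

Step 13
Reactants: 17 tert-butyl(2-{(3S,5S)-3,5-dimethyl-5-[(7E,9E,12Z)-pentadeca-7,9,12-trien-1-yl]-1,2-dioxolan-3-yl}ethoxy)diphenylsilane
Product: 18 2-{(3S,5S)-3,5-dimethyl-5-[(7E,9E,12Z)-pentadeca-7,9,12-trien-1-yl]-1,2-dioxolan-3-yl}ethan-1-ol
Conditions: Bu4NF, THF, 0 °C → rt
Reagents that add atoms: none
Why: Fluoride-driven cleavage of the silyl ether (Si–F bond formation), to which the peroxide and the triene are inert.

Step 14
Reactants: 18 2-{(3S,5S)-3,5-dimethyl-5-[(7E,9E,12Z)-pentadeca-7,9,12-trien-1-yl]-1,2-dioxolan-3-yl}ethan-1-ol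
Product: 19 {(3R,5S)-3,5-dimethyl-5-[(7E,9E,12Z)-pentadeca-7,9,12-trien-1-yl]-1,2-dioxolan-3-yl}acetaldehyde
Conditions: Dess–Martin periodinane, CH2Cl2, 0 °C → rt; crude product used at once
Reagents that add atoms: none
Why: Dess–Martin oxidation under non-basic conditions, which spares the triene and avoids E1cB opening of the ring from the β-peroxy aldehyde (the change of descriptor at C3 is only a change of CIP priority).

Step 15
Reactants: 19 {(3R,5S)-3,5-dimethyl-5-[(7E,9E,12Z)-pentadeca-7,9,12-trien-1-yl]-1,2-dioxolan-3-yl}acetaldehyde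
Product: 20 {(3R,5S)-3,5-dimethyl-5-[(7E,9E,12Z)-pentadeca-7,9,12-trien-1-yl]-1,2-dioxolan-3-yl}acetic acid (CNP0215994.1)
Conditions: NaClO2, NaH2PO4, 2-methylbut-2-ene (excess), t-BuOH/H2O, 0 °C → rt
Reagents that add atoms: sodium chlorite, [Na+].[O-]Cl=O
Why: Pinnick oxidation, in which chlorous acid oxidises only the aldehyde, the hypochlorous acid formed is scavenged by 2-methylbut-2-ene before it can attack the triene, and the weakly acidic buffer keeps the β-peroxy carbonyl unit from ring-opening.

**Compound list**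

1 | 6-bromohexan-1-ol | OCCCCCCBr | starting material
2 | (2-methylprop-2-en-1-yl)magnesium chloride | C=C(C)C[Mg]Cl | starting material
3 | 8-methylnon-8-en-1-ol | C=C(C)CCCCCCCO | intermediate
4 | 8-methylnon-8-en-1-yl acetate | C=C(C)CCCCCCCOC(C)=O | intermediate
5 | 8-hydroperoxy-8-methoxynonyl acetate (racemic) | CC(OC)(OO)CCCCCCCOC(C)=O | intermediate
6 | 8-methoxy-8-[(triethylsilyl)peroxy]nonyl acetate (racemic) | CC(OC)(OO[Si](CC)(CC)CC)CCCCCCCOC(C)=O | intermediate
7 | 3-methylbut-3-en-1-ol | C=C(C)CCO | starting material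
8 | tert-butyl[(3-methylbut-3-en-1-yl)oxy]diphenylsilane | C=C(C)CCO[Si](c1ccccc1)(c1ccccc1)C(C)(C)C | intermediate
9 | 7-[(3S,5S)-5-(2-{[tert-butyl(diphenyl)silyl]oxy}ethyl)-3,5-dimethyl-1,2-dioxolan-3-yl]heptyl acetate | CC(=O)OCCCCCCC[C@@]1(C)C[C@](C)(CCO[Si](c2ccccc2)(c2ccccc2)C(C)(C)C)OO1 | intermediate
10 | 7-[(3S,5S)-5-(2-{[tert-butyl(diphenyl)silyl]oxy}ethyl)-3,5-dimethyl-1,2-dioxolan-3-yl]heptan-1-ol | OCCCCCCC[C@@]1(C)C[C@](C)(CCO[Si](c2ccccc2)(c2ccccc2)C(C)(C)C)OO1 | intermediate
11 | 7-[(3S,5S)-5-(2-{[tert-butyl(diphenyl)silyl]oxy}ethyl)-3,5-dimethyl-1,2-dioxolan-3-yl]heptanal | O=CCCCCCC[C@@]1(C)C[C@](C)(CCO[Si](c2ccccc2)(c2ccccc2)C(C)(C)C)OO1 | intermediate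
12 | (triphenylphosphoranylidene)acetaldehyde | O=CC=P(c1ccccc1)(c1ccccc1)c1ccccc1 | starting material
13 | (2E)-9-[(3S,5S)-5-(2-{[tert-butyl(diphenyl)silyl]oxy}ethyl)-3,5-dimethyl-1,2-dioxolan-3-yl]non-2-enal | O=C/C=C/CCCCCC[C@@]1(C)C[C@](C)(CCO[Si](c2ccccc2)(c2ccccc2)C(C)(C)C)OO1 | intermediate
14 | (3Z)-hex-3-en-1-ol | CC/C=C\CCO | starting material
15 | 2-{[(3Z)-hex-3-en-1-yl]sulfanyl}-1,3-benzothiazole | CC/C=C\CCSc1nc2ccccc2s1 | intermediate
16 | 2-{[(3Z)-hex-3-en-1-yl]sulfonyl}-1,3-benzothiazole | CC/C=C\CCS(=O)(=O)c1nc2ccccc2s1 | intermediate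
17 | tert-butyl(2-{(3S,5S)-3,5-dimethyl-5-[(7E,9E,12Z)-pentadeca-7,9,12-trien-1-yl]-1,2-dioxolan-3-yl}ethoxy)diphenylsilane | CC/C=C\C/C=C/C=C/CCCCCC[C@@]1(C)C[C@](C)(CCO[Si](c2ccccc2)(c2ccccc2)C(C)(C)C)OO1 | intermediate
18 | 2-{(3S,5S)-3,5-dimethyl-5-[(7E,9E,12Z)-pentadeca-7,9,12-trien-1-yl]-1,2-dioxolan-3-yl}ethan-1-ol | CC/C=C\C/C=C/C=C/CCCCCC[C@@]1(C)C[C@](C)(CCO)OO1 | intermediate
19 | {(3R,5S)-3,5-dimethyl-5-[(7E,9E,12Z)-pentadeca-7,9,12-trien-1-yl]-1,2-dioxolan-3-yl}acetaldehyde | CC/C=C\C/C=C/C=C/CCCCCC[C@@]1(C)C[C@](C)(CC=O)OO1 | intermediate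
20 | {(3R,5S)-3,5-dimethyl-5-[(7E,9E,12Z)-pentadeca-7,9,12-trien-1-yl]-1,2-dioxolan-3-yl}acetic acid | CC/C=C\C/C=C/C=C/CCCCCC[C@@]1(C)C[C@](C)(CC(=O)O)OO1 | target

**Step count**

Total: 15 steps. Longest linear sequence: 12 steps (steps 1–4, 6–9 and 12–15, from 1 to 20).

**Steps most likely to fail, with fallbacks**

First, step 6 (the annulation). After the C4–C5 bond has formed, the tertiary cation at C3 may lose a proton or pick up chloride instead of closing onto oxygen. Facial discrimination in the closure is expected to be weak, so the cis and trans racemates may form in similar amounts and be hard to separate. The fallback closes the ring in a separate, known step; it sets out from 7 and 6 and comes back at 9.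
- 3-Methylbut-3-en-1-ol 7 is dilithiated (n-BuLi, TMEDA) and silylated with Me3SiCl to give, after hydrolysis of the O-silyl group, 3-[(trimethylsilyl)methyl]but-3-en-1-ol F1.
- F1 is protected (t-BuPh2SiCl, imidazole) as tert-butyl({3-[(trimethylsilyl)methyl]but-3-en-1-yl}oxy)diphenylsilane F2.
- SnCl4-promoted Hosomi–Sakurai-type allylation of the peroxycarbenium ion from 6 with this allylsilane, the β-silyl cation collapsing by loss of the trimethylsilyl group, would give 12-{[tert-butyl(diphenyl)silyl]oxy}-8-methyl-10-methylidene-8-[(triethylsilyl)peroxy]dodecyl acetate F3.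
- Brief treatment with HF·pyridine frees the hydroperoxide, 12-{[tert-butyl(diphenyl)silyl]oxy}-8-hydroperoxy-8-methyl-10-methylidenedodecyl acetate F4.
- Cycloperoxymercuration with Hg(OAc)2 followed by exchange with KBr closes the ring (O-attack at the more substituted alkene carbon) to bromo{[3-(7-acetoxyheptyl)-5-(2-{[tert-butyl(diphenyl)silyl]oxy}ethyl)-3-methyl-1,2-dioxolan-5-yl]methyl}mercury F5.
- NaBH4 in aqueous NaOH then replaces mercury by hydrogen and should give racemic cis/trans 9, which rejoins the route at 9 with the same separations.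

Second, step 12 (the Julia olefination). The elimination may not equilibrate fully, which would leave incomplete E selectivity at C9′=C10′; the amide base may deprotonate the enal at C6′, or the metalated sulfone may condense with itself. The fallback replaces the olefination by a stereospecific sp2–sp2 coupling; it sets out from 11 and 14 and comes back at 17.
- Aldehyde 11 is treated with lithiated bis(pinacolato)borylmethane (from the bis-boronate and lithium 2,2,6,6-tetramethylpiperidide, THF, −78 °C → rt; boron–Wittig olefination) to give tert-butyl(2-{(3S,5S)-3,5-dimethyl-5-[(7E)-8-(4,4,5,5-tetramethyl-1,3,2-dioxaborolan-2-yl)oct-7-en-1-yl]-1,2-dioxolan-3-yl}ethoxy)diphenylsilane F6.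
- Alcohol 14 is oxidised with Dess–Martin periodinane to (3Z)-hex-3-enal F7, which is used at once in a Takai olefination (CHI3, CrCl2, THF/dioxane) to give (1E,4Z)-1-iodohepta-1,4-diene F8; no peroxide is present at this stage.
- Suzuki–Miyaura coupling of the boronate with the iodide (PdCl2(dppf), aqueous K3PO4, THF, rt) proceeds with retention at both alkenes and should give 17.

Third, step 9 (the formyl-olefination). The unbranched aldehyde may react slowly with the stabilised ylide, which would call for prolonged heating of the peroxide, and the product enal may be homologated a second time to a dienal. The fallback builds the enal in three controlled operations; it sets out from 11 and comes back at 13.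
- Horner–Wadsworth–Emmons reaction of 11 with triethyl phosphonoacetate (LiCl, DBU, MeCN) gives ethyl (2E)-9-[(3S,5S)-5-(2-{[tert-butyl(diphenyl)silyl]oxy}ethyl)-3,5-dimethyl-1,2-dioxolan-3-yl]non-2-enoate F9.
- Reduction with i-Bu2AlH (CH2Cl2, −78 °C) gives (2E)-9-[(3S,5S)-5-(2-{[tert-butyl(diphenyl)silyl]oxy}ethyl)-3,5-dimethyl-1,2-dioxolan-3-yl]non-2-en-1-ol F10.
- Oxidation of the allylic alcohol with MnO2 (CH2Cl2, rt) gives 13.

Further compounds
F1 | step 6 | 3-[(trimethylsilyl)methyl]but-3-en-1-ol | C=C(C[Si](C)(C)C)CCO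
F2 | step 6 | tert-butyl({3-[(trimethylsilyl)methyl]but-3-en-1-yl}oxy)diphenylsilane | C=C(C[Si](C)(C)C)CCO[Si](c1ccccc1)(c1ccccc1)C(C)(C)C
F3 | step 6 | 12-{[tert-butyl(diphenyl)silyl]oxy}-8-methyl-10-methylidene-8-[(triethylsilyl)peroxy]dodecyl acetate (racemic) | CC(=O)OCCCCCCCC(C)(OO[Si](CC)(CC)CC)CC(=C)CCO[Si](c1ccccc1)(c1ccccc1)C(C)(C)C
F4 | step 6 | 12-{[tert-butyl(diphenyl)silyl]oxy}-8-hydroperoxy-8-methyl-10-methylidenedodecyl acetate (racemic) | CC(=O)OCCCCCCCC(C)(OO)CC(=C)CCO[Si](c1ccccc1)(c1ccccc1)C(C)(C)C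
F5 | step 6 | bromo{[3-(7-acetoxyheptyl)-5-(2-{[tert-butyl(diphenyl)silyl]oxy}ethyl)-3-methyl-1,2-dioxolan-5-yl]methyl}mercury (cis and trans racemates) | CC(=O)OCCCCCCCC1(C)CC(C[Hg]Br)(CCO[Si](c2ccccc2)(c2ccccc2)C(C)(C)C)OO1
F6 | step 12 | tert-butyl(2-{(3S,5S)-3,5-dimethyl-5-[(7E)-8-(4,4,5,5-tetramethyl-1,3,2-dioxaborolan-2-yl)oct-7-en-1-yl]-1,2-dioxolan-3-yl}ethoxy)diphenylsilane | CC1(C)OB(/C=C/CCCCCC[C@@]2(C)C[C@](C)(CCO[Si](c3ccccc3)(c3ccccc3)C(C)(C)C)OO2)OC1(C)C
F7 | step 12 | (3Z)-hex-3-enal | CC/C=C\CC=O
F8 | step 12 | (1E,4Z)-1-iodohepta-1,4-diene | CC/C=C\C/C=C/I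
F9 | step 9 | ethyl (2E)-9-[(3S,5S)-5-(2-{[tert-butyl(diphenyl)silyl]oxy}ethyl)-3,5-dimethyl-1,2-dioxolan-3-yl]non-2-enoate | CCOC(=O)/C=C/CCCCCC[C@@]1(C)C[C@](C)(CCO[Si](c2ccccc2)(c2ccccc2)C(C)(C)C)OO1
F10 | step 9 | (2E)-9-[(3S,5S)-5-(2-{[tert-butyl(diphenyl)silyl]oxy}ethyl)-3,5-dimethyl-1,2-dioxolan-3-yl]non-2-en-1-ol | OC/C=C/CCCCCC[C@@]1(C)C[C@](C)(CCO[Si](c2ccccc2)(c2ccccc2)C(C)(C)C)OO1
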